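The step that makes Q has a rate constant of 23 L mol⁻¹ s⁻¹, 59.0 times that of the step that eats Q with J, 0.39 L mol⁻¹ s⁻¹, and we reckon from that gap.

    L + Q → L.Q (k1 = 0.11 L mol⁻¹ s⁻¹)
    Q + J → Q.J (k2 = 0.39 L mol⁻¹ s⁻¹)
    L + E → Q + J (k3 = 23 L mol⁻¹ s⁻¹)

| setting | green | red | ochre | amber |
|---|---|---|---|---|
| L | 0.40 M | 0.40 M | 0.40 M | 0.40 M (fed, over 6.00 s) |
| E | 0.392 M | 0.392 M (fed, over 6.00 s) | 0.392 M | 0.392 M |
| remark | one stirred flow tank at steady state, fed with the mixture as stated, mean residence time 6.0 s | a stirred flask in which E is dosed at a steady rate over 6.00 s without added volume, worked up at 6.0 s | everything together in a closed stirred flask, run for 6.0 s | a stirred flask in which L is dosed at a steady rate over 6.00 s without added volume, worked up at 6.0 s |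
| time |  | 6.0 s | 6.0 s | 6.0 s |

1. the set-up with the highest amount of Q at the outlet or at the end, in percent of the L put in ("none" if the first two lie within 2 percentage points) (green / red / ochre / amber / none)
2. amount of Q at the outlet or at the end, in percent of the L put in, green
3. amount of Q at the outlet or at the end, in percent of the L put in, red
4. amount of Q at the outlet or at the end, in percent of the L put in, ochre
5. amount of Q at the outlet or at the end, in percent of the L put in, amber

- percent here means L units held: one L.Q counts as two
- the stated concentrations are those of everything mixed, before any reaction; amounts are the same in each set-up
- the feed brings no volume worth counting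
- run time (red): 6.0 s

The bench rule is to treat the fast step as finished at once. In ochre, L and E meet on a clock of about 0.109 s, so E, the limiting reagent at 0.392 M against 0.40 M of L, becomes equal amounts of Q and J. We name the clock of what follows the pairing time: the inverse of the rate constant of Q + J → Q.J times the concentration of the pair, 6.54 s at the full charge, far longer than the fast step. Q then falls as its starting concentration divided by one plus time over pairing time, which gives ochre 51.1% at 6.0 s.

Dosing spreads the same pairing over the run. With x the square root of dosing time over pairing time, 0.958, Q is the charge of E times tanh(x)/x, or 76.1% in red and amber alike.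

That figure is too high, and the border comes from the feed rate over the fast constant. Its square root is the level at which L and E must stand, when nearly equal, to consume the dose: 0.0533 M, or 13.3% of the L. Subtracting it leaves 62.8% for both dosed flasks. In green the same lag, put into the tank balance, gives 55.7%. So we expect a dosed flask to win, but our reckoning cannot separate red from amber.

The forecast does separate them. It names amber, with 54.8% for green, 63.5% for red, 53% for ochre and 67% for amber, on the ground that “dosing over the full 6 s beats the batch and the stirred tank”.

The simulation gives 54.8% for green, 64.7% for red, 52.4% for ochre and 68.3% for amber, so amber leads red by 3.6 percentage points. In red at 2.84 s, J has a half-life of 11 s by pairing with Q, shorter than the 29 s of Q by L + Q. That second half-life is longer than the run of 6.0 s. The pairing time puts ochre at 9.63% by 60.0 s, where it reads 9.00%. Red at 6.00 s holds Q at 64.7% of the L with J at 0.274 M; reckoned on that Q, and counting neither the L nor the E still there, the pairing time is 9.91 s, which gives 33.9% at 15.0 s, where red reads 35.3%.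

Its constants stand for no real mixture; the result is computed.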